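## Structural features

The target is a 14-membered carbocycle (C1–C14). An α-methylene-γ-butyrolactone (C15, C16, O, C14, C1; exocyclic C15=C17) is fused to it across C1–C14 with H1 and H14 anti. C13 (acetate), C14 (lactone oxygen) and C1 are contiguous stereocentres, and the two C–O bonds at C13 and C14 are syn along the chain C12–C13–C14–C1. Separated from C1 only by the C2 methylene lies the trisubstituted (3S,4S)-oxirane with C2 and C5 trans. Two E-trisubstituted alkenes (C7=C8, C11=C12) complete the ring. The fragile groups are the α-methylene lactone (Michael acceptor, base-sensitive), the oxirane (acid-labile, and opened at once by a radical on C2) and the allylic acetate (acyl shift to a neighbouring alkoxide). The real difficulty is the order of events: a macrocycle has to be closed in the presence of other alkenes, and each of the three fragile groups rules out a class of reagents. The key step exploits the fact that C15 is bonded to C1 and, through C16 and the ring oxygen, to C14. An ether tether on O14 of a ring holding a C1=C2 alkene puts a C15 radical five atoms from C1, so the oxolane and the C1 centre can be added to a finished 14-membered ring with C14 choosing the face.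

## Logic of the disconnections

In 26 the C3–O bond of the oxirane is cut, leading through 25 and 24 to the dioxolane 23. An oxirane next to C2 cannot survive radical chemistry at C1, whereas a dioxolane can. The forward closure is an SN2 attack of O4 on C3, so 23–25 must be the erythro (3R,4S) series, and the base must spare the acetate and the unsaturated lactone.

23 is simplified to 22 by removing the carbonyl oxygen at C16. This turns the lactone into a plain cyclic allyl ether that a tin hydride step can deliver. The forward step must oxidise one CH2, the only one that is both allylic and next to oxygen, among several allylic positions.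

22 is cut at C1–C15, which opens the oxolane and removes the C1 stereocentre, giving 21. The cut is made here because a C15 vinyl radical tethered through O14 reaches C1 in a 5-exo mode. The forward step must close faster than the radical is reduced, attack the face of C1 anti to C13, and have the C2 radical reduced before it finds C7.

21 is taken back through 20 and 19 to 17 and 18 by cutting the O14–C16 ether bond and the acetyl group. The ether is made by alkylating an alkoxide on O14, and an acetate on O13 would migrate to that alkoxide. O13 therefore carries a silyl group that resists 1,2-shift during the alkylation and is exchanged for acetate afterwards.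

17 is opened at C1=C2, the only disubstituted alkene of the ring, to the diene 16. Its geometry is erased in the key step, so E-selectivity matters only for a uniform precursor. The forward metathesis must start at the C14 vinyl group, because an alkylidene on C2 could close a six-membered ring onto C7=C8.

16 is traced through 15 and 14 to 8 and 9 by cutting C13–C14. One reagent-controlled step then sets both C13 and C14 and brings in C14, C1 and a differentiated O14. The forward step must be syn-selective and override the distant C3/C4 centres.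

8 is reduced in oxidation level at C13 to 7 and then to the methyl compound 6. This lets the whole C2–C13 chain with its three methyls come from one precursor. The forward oxidation must pick the E-methyl of the terminal alkene.

6 is taken back through 5 to 2 and then 1. The vinyl carbon on C2 and the O3 oxygen are removed, and C3 and C4 return to the E-alkene. Epoxidation sets C4 and the absolute sense, and a Payne shift followed by one-carbon extension inverts C3 and adds the vinyl group in one operation. The forward step must open the rearranged terminal oxirane and not the original one.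

## Other disconnections considered

Alternative 1: The cut is the C5–C6 single bond, with C4 as a ketone and C5 bearing a phenylsulfonyl group. In the forward step Pd(PPh3)4 would ionise a primary allylic carbonate at C6, and the β-keto sulfone carbanion at C5 would attack the unsubstituted allyl terminus under high dilution to give A1 as a C5 epimer mixture.
- In its favour: ring closure of a soft carbanion on an allyl complex of palladium is among the most dependable ways to a 14-membered carbocycle. The lactone and its three centres are finished before cyclisation, no alkene is formed or endangered, and neither tin hydride nor chromium is needed.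
- Against it here: after A1 there remain desulfonylation, methyl addition to the macrocyclic C4 ketone (chelation to the C3 ether being the only control, with the lactone carbonyl competing), removal of the C3 ether, mesylation and oxirane closure, α-methylenation with strong base, and silyl-to-acetyl exchange at C13. The C6–C8 allyl unit may lose its 7E geometry, and the chain must be built from two fragments.
- Comparison: in structure, A1 has C1, C13 and C14 settled but lacks C4 and C17. In mechanism, its ring closure is the better of the two, more secure than the metathesis of step 9 and free of radical side paths. In step economy it is poorer, with about seven operations after the key step against four, and C4 is substrate-controlled there but reagent-controlled here.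

Alternative 2: The cut is C11–C12, taken as an alkyne. In the forward step Mo(≡CC6H4OMe)(OSiPh3)3 would metathesise two methyl-capped alkynes to the cycloalkyne A2 with loss of but-2-yne.
- In its favour: the catalyst ignores alkenes, so the methylene lactone and the 7E alkene are spectators, and oxirane and lactone are already in place. About four operations follow A2 (desilylation, hydroxyl-directed trans-hydrostannation, methyl-for-tin exchange, acetylation).
- Against it here: the 11E trisubstituted alkene must be made late, next to C13, on a substrate that holds an oxirane and a Michael acceptor. The Lewis-acidic molybdenum centre meets the oxirane. Both halves of the diyne need separate asymmetric syntheses, because 1 cannot be used whole.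
- Comparison: in chemoselectivity of ring closure it is better than the chosen plan, and it avoids the C–H oxidation. The length after the key step is equal. It is worse in the length before the key step and in the late alkene construction.

Alternative 3: The cut is C1–C2. In the forward step a primary C2 radical, made from the iodide with (Bu3Sn)2 and light, would add to C1 of an α-(phenylsulfonylmethyl)butenolide anti to the C14 substituent and expel PhSO2, giving A3. A3 is identical with 23 of the chosen route.
- In its favour: the ring, C1 and the C15=C17 methylene arise in one operation at the right oxidation level. No allylic oxidation is needed and the last three steps are shared. Face control at C1 on a flat five-membered ring is at least as secure as in the chosen plan.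
- Against it here: the C2 radical sits six atoms from C7 and cis to C5 on the dioxolane. Its 6-exo closure onto C7=C8 is expected to compete with, and probably outrun, the slow 14-membered closure, and no hydrogen donor is present to intercept it.
- Comparison: the same C2 radical appears in the chosen plan, but only after both rings exist and in the presence of Bu3SnH. Alternative 3 is better in steps after ring closure (three against four) and about equal before it. The chosen plan closes the large ring without radicals and gives the radical the fast 5-exo task, which is the sounder allocation.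

Key step: step 13

Remark (numbering): every intermediate carries the atom numbers of the target (ring C1–C14, methylene unit C15–C17, methyls C18–C20 on C4, C8, C12).

Remark (correction): because the oxirane is closed with inversion at C3, the masked diol must be erythro (3R,4S). Syn-dihydroxylation of the (2E)-alkene of 1 would give the threo diol and then the cis-oxirane, so C3 and C4 are set by epoxidation followed by inversion at C3.

Remark (structures): "trans" at the ring fusion means H1 and H14 anti. 21 and 22 match the target at C1, C4, C13 and C14 and are deliberately epimeric at C3.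

Remark (assumption): the Payne rearrangement–sulfonium ylide homologation of 2,3-epoxy alcohols is assumed to extend to the 3,3-disubstituted oxirane of 2.

## Route

Step 1
Reactants: 1 (2E,6E)-farnesol
Product: 2 (2S,3S)-2,3-epoxyfarnesol
Conditions: Ti(OiPr)4 (10 mol%), L-(+)-diisopropyl tartrate (12 mol%), t-BuOOH, 4 Å MS, CH2Cl2, −20 °C
Reagents that add atoms: tert-butyl hydroperoxide, CC(C)(C)OO
Why: Katsuki–Sharpless asymmetric epoxidation touches only the allylic alcohol alkene; the L-(+)-tartrate complex delivers oxygen to the face that gives (2S,3S), which fixes C4 and the sense of the final oxirane.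

Step 2
Reactants: 2 (2S,3S)-2,3-epoxyfarnesol
Product: 5 (3R,4S,7E)-4,8,12-trimethyltrideca-1,7,11-triene-3,4-diol, via Payne-rearranged terminal epoxide 3 (not isolated), via sulfonium alkoxide 4 (not isolated)
Conditions: Me3S+ I− (5 equiv), n-BuLi (4.8 equiv), THF, −10 °C to rt
Reagents that add atoms: trimethylsulfonium iodide, C[S+](C)C.[I-]
Why: Payne rearrangement (the C2 alkoxide attacks C3 with inversion) gives the terminal oxirane 3, which dimethylsulfonium methylide opens at its CH2; the sulfonium alkoxide 4 then eliminates dimethyl sulfide (one-carbon homologation of a terminal epoxide to an allylic alcohol). C3 is inverted, C4 is untouched and the vinyl carbon is added.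

Step 3
Reactants: 5 (3R,4S,7E)-4,8,12-trimethyltrideca-1,7,11-triene-3,4-diol
Product: 6 (4S,5R)-4-[(3E)-4,8-dimethylnona-3,7-dien-1-yl]-2,2,4-trimethyl-5-vinyl-1,3-dioxolane
Conditions: 2,2-dimethoxypropane, PPTS (cat.), CH2Cl2, rt
Reagents that add atoms: 2,2-dimethoxypropane, COC(C)(C)OC
Why: acid-catalysed transketalisation ties the secondary and tertiary hydroxyls into a dioxolane without touching a stereocentre; PPTS is too weak to protonate the trisubstituted alkenes.

Step 4
Reactants: 6 (4S,5R)-4-[(3E)-4,8-dimethylnona-3,7-dien-1-yl]-2,2,4-trimethyl-5-vinyl-1,3-dioxolane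
Product: 7 (2E,6E)-2,6-dimethyl-9-[(4S,5R)-2,2,4-trimethyl-5-vinyl-1,3-dioxolan-4-yl]nona-2,6-dien-1-ol
Conditions: SeO2 (0.3 equiv), t-BuOOH (3 equiv), salicylic acid (0.1 equiv), CH2Cl2, 0 °C to rt, stopped at partial conversion
Reagents that add atoms: selenium dioxide, O=[Se]=O (transfers the oxygen); tert-butyl hydroperoxide, CC(C)(C)OO (re-oxidant)
Why: catalytic SeO2 allylic oxidation (ene reaction, then 2,3-shift) prefers the E-methyl of the terminal, most accessible trisubstituted alkene, as in farnesyl derivatives; the vinyl group is inert, and running to partial conversion limits attack at C7=C8.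

Step 5
Reactants: 7 (2E,6E)-2,6-dimethyl-9-[(4S,5R)-2,2,4-trimethyl-5-vinyl-1,3-dioxolan-4-yl]nona-2,6-dien-1-ol
Product: 8 (2E,6E)-2,6-dimethyl-9-[(4S,5R)-2,2,4-trimethyl-5-vinyl-1,3-dioxolan-4-yl]nona-2,6-dienal
Conditions: MnO2 (20 equiv), CH2Cl2, rt
Reagents that add atoms: none
Why: MnO2 oxidises only the allylic alcohol and keeps the 11E geometry; any enal already formed in step 4 is combined here.

Step 6
Reactants: 8 (2E,6E)-2,6-dimethyl-9-[(4S,5R)-2,2,4-trimethyl-5-vinyl-1,3-dioxolan-4-yl]nona-2,6-dienal; 9 allyl 4-methoxybenzyl ether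
Product: 14 (3S,4S,5E,9E)-3-(4-methoxybenzyloxy)-5,9-dimethyl-12-[(4S,5R)-2,2,4-trimethyl-5-vinyl-1,3-dioxolan-4-yl]dodeca-1,5,9-trien-4-ol, via lithiated allyl ether 10 (not isolated), via methoxyborate 11 (not isolated), via alkoxyallylborane 12 (not isolated), via borinate adduct 13 (not isolated)
Conditions: s-BuLi, THF, −78 °C; (+)-Ipc2BOMe, −78 °C; BF3·OEt2; then 8, −78 °C to rt; NaOH, H2O2
Reagents that add atoms: none
Why: Brown γ-alkoxyallylboration; the chelated (Z)-allyl unit reacts through a chair transition state to give the syn 1,2-diol monoether. The isopinocampheyl groups from (−)-α-pinene direct attack to the aldehyde face that gives 13S, hence (13S,14S) in target numbering, overriding the remote C3/C4 centres.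

Step 7
Reactants: 14 (3S,4S,5E,9E)-3-(4-methoxybenzyloxy)-5,9-dimethyl-12-[(4S,5R)-2,2,4-trimethyl-5-vinyl-1,3-dioxolan-4-yl]dodeca-1,5,9-trien-4-ol
Product: 15 4-O-triisopropylsilyl ether of 14
Conditions: TIPSOTf, 2,6-lutidine, CH2Cl2, 0 °C to rt
Reagents that add atoms: triisopropylsilyl trifluoromethanesulfonate, CC(C)[Si](C(C)C)(C(C)C)OS(=O)(=O)C(F)(F)F
Why: silylation of the hindered allylic alcohol with the silyl triflate; the bulky triisopropylsilyl group is chosen because it resists 1,2-shift to a neighbouring alkoxide in step 10, where an acetate would migrate.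

Step 8
Reactants: 15 4-O-triisopropylsilyl ether of 14
Product: 16 (3S,4S,5E,9E)-5,9-dimethyl-4-(triisopropylsilyloxy)-12-[(4S,5R)-2,2,4-trimethyl-5-vinyl-1,3-dioxolan-4-yl]dodeca-1,5,9-trien-3-ol
Conditions: DDQ, CH2Cl2/pH 7 buffer (10:1), 0 °C
Reagents that add atoms: none
Why: oxidative cleavage of the 4-methoxybenzyl ether (hydride abstraction to the oxocarbenium ion, then hydrolysis); silyl ether, dioxolane and alkenes are inert under buffered conditions.

Step 9
Reactants: 16 (3S,4S,5E,9E)-5,9-dimethyl-4-(triisopropylsilyloxy)-12-[(4S,5R)-2,2,4-trimethyl-5-vinyl-1,3-dioxolan-4-yl]dodeca-1,5,9-trien-3-ol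
Product: 17 (1E,3R,4S,7E,11E,13S,14S)-3,4-(isopropylidenedioxy)-4,8,12-trimethyl-13-(triisopropylsilyloxy)cyclotetradeca-1,7,11-trien-14-ol
Conditions: (PCy3)2Cl2Ru=CHPh (first-generation Grubbs catalyst, 15 mol% in portions), CH2Cl2 (1 mM), 40 °C
Reagents that add atoms: none
Why: ring-closing metathesis of the two vinyl groups with loss of ethene; the free allylic hydroxyl on C14 should make the catalyst load at the C14 vinyl, and the first-generation catalyst reacts poorly with trisubstituted alkenes, which disfavours six-ring closure of a C2 alkylidene onto C7=C8. The E alkene is expected to predominate because both allylic carbons are substituted.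

Step 10
Reactants: 17 (1E,3R,4S,7E,11E,13S,14S)-3,4-(isopropylidenedioxy)-4,8,12-trimethyl-13-(triisopropylsilyloxy)cyclotetradeca-1,7,11-trien-14-ol; 18 2,3-dibromopropene
Product: 19 14-O-(2-bromoprop-2-en-1-yl) ether of 17
Conditions: NaH, Bu4NI (cat.), THF, 0 °C to rt
Reagents that add atoms: none
Why: Williamson etherification, SN2 at the allylic CH2Br of 18 by the C14 alkoxide; the vinylic bromide does not react and the triisopropylsilyl group on O13 should stay in place.

Step 11
Reactants: 19 14-O-(2-bromoprop-2-en-1-yl) ether of 17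
Product: 20 (1E,3R,4S,7E,11E,13S,14S)-14-(2-bromoprop-2-en-1-yloxy)-3,4-(isopropylidenedioxy)-4,8,12-trimethylcyclotetradeca-1,7,11-trien-13-ol
Conditions: Bu4NF, AcOH (1:1), THF, rt
Reagents that add atoms: none
Why: fluoride desilylation; buffering with acetic acid lowers the basicity so the 2-bromoalkene is not dehydrobrominated.

Step 12
Reactants: 20 (1E,3R,4S,7E,11E,13S,14S)-14-(2-bromoprop-2-en-1-yloxy)-3,4-(isopropylidenedioxy)-4,8,12-trimethylcyclotetradeca-1,7,11-trien-13-ol
Product: 21 13-O-acetate of 20
Conditions: Ac2O, pyridine, DMAP (cat.), CH2Cl2, rt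
Reagents that add atoms: acetic anhydride, CC(=O)OC(C)=O
Why: DMAP-catalysed acylation of the hindered allylic alcohol; with O14 already etherified no acyl shift is possible, and the acetate makes the C13–H bond less prone to hydrogen transfer in step 13.

Step 13
Reactants: 21 13-O-acetate of 20
Product: 22 (1S,3R,4S,7E,11E,13S,14S)-13-acetoxy-3,4-(isopropylidenedioxy) macrocycle trans-fused at C1/C14 to a 3-methyleneoxolane (O on C14; C15 on C1; C16 = CH2)
Conditions: Bu3SnH (1.3 equiv), Et3B (0.3 equiv), air, PhMe (0.01 M), 0 °C to rt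
Reagents that add atoms: none
Why: Bu3Sn• abstracts bromine from 21, and the σ-vinyl radical at C15 adds to C1, the near carbon of the C1=C2 alkene; the secondary C2 radical is then reduced by Bu3SnH and the chain continues. The closest known reaction type is the tin hydride cyclisation of 2-bromoallyl ethers of allylic alcohols to 3-methyleneoxolanes, the vinyl-radical form of the Ueno–Stork reaction. The oxolane (O, C14, C1, C15, C16) closes in the 5-exo-trig mode and forms the C1–C15 bond. C1 is controlled by C14: the C14–H bond lies near the plane of the E-alkene, so the oxygen tether and C13 sit on opposite faces, and a chair-like transition state with the C14–C13 bond pseudo-equatorial delivers C15 anti to C13, giving the trans fusion (1S). Three selectivities are needed: 5-exo attack at C1 over 6-exo attack at the more substituted C12; ring closure over 1,5-hydrogen transfer from C13–H, which the acetate deactivates; and reduction of the C2 radical over transannular 6-exo addition to C7. The last is helped by low temperature, because hydrogen transfer from tin has the lower barrier, which is why Et3B/air initiation is preferred to AIBN at 80 °C. The dioxolane keeps the C3–O bond from fragmenting next to the C2 radical.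

Step 14
Reactants: 22 (1S,3R,4S,7E,11E,13S,14S)-13-acetoxy-3,4-(isopropylidenedioxy) macrocycle trans-fused at C1/C14 to a 3-methyleneoxolane
Product: 23 (1S,3R,4S,7E,11E,13S,14S)-13-acetoxy-3,4-(isopropylidenedioxy) α-methylene-γ-lactone (C16 = C=O)
Conditions: CrO3 (20 equiv), 3,5-dimethylpyrazole (20 equiv), CH2Cl2, −20 °C
Reagents that add atoms: chromium trioxide, O=[Cr](=O)=O
Why: allylic oxidation with the CrO3–3,5-dimethylpyrazole complex; the C16 hydrogens are both allylic and next to the ring oxygen, so they are abstracted first, which is the known conversion of 3-methyleneoxolanes into α-methylene-γ-lactones.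

Step 15
Reactants: 23 (1S,3R,4S,7E,11E,13S,14S)-13-acetoxy-3,4-(isopropylidenedioxy) α-methylene-γ-lactone
Product: 24 (1S,3R,4S,7E,11E,13S,14S)-13-acetoxy-3,4-dihydroxy α-methylene-γ-lactone
Conditions: AcOH/H2O/THF (3:1:1), 45 °C
Reagents that add atoms: none
Why: mild acid hydrolysis of the ketal; the acetate, the unsaturated lactone and the trisubstituted alkenes tolerate aqueous acetic acid.

Step 16
Reactants: 24 (1S,3R,4S,7E,11E,13S,14S)-13-acetoxy-3,4-dihydroxy α-methylene-γ-lactone
Product: 25 3-O-methanesulfonate of 24
Conditions: MsCl (1.1 equiv), Et3N, CH2Cl2, −20 to 0 °C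
Reagents that add atoms: methanesulfonyl chloride, CS(=O)(=O)Cl
Why: selective sulfonylation of the secondary C3 hydroxyl; the tertiary C4 hydroxyl is too hindered to react with one equivalent at low temperature.

Step 17
Reactants: 25 3-O-methanesulfonate of 24
Product: 26 target (1S,3S,4S,7E,11E,13S,14S)
Conditions: NaN(SiMe3)2 (1.05 equiv), THF, −78 to 0 °C
Reagents that add atoms: none
Why: intramolecular Williamson closure (3-exo-tet); the C4 alkoxide displaces the mesylate with inversion at C3, giving the (3S,4S) trans-oxirane. One equivalent of a hindered, non-nucleophilic base at low temperature should spare the acetate and the methylene lactone.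

## Compound list

1 | (2E,6E)-farnesol | CC(C)=CCC/C(C)=C/CC/C(C)=C/CO | starting material
2 | (2S,3S)-2,3-epoxyfarnesol | OC[C@@H]1O[C@@]1(C)CC/C=C(\C)CCC=C(C)C | intermediate
3 | (2S,5E)-6,10-dimethyl-2-[(2R)-oxiran-2-yl]undeca-5,9-dien-2-ol, formed as its lithium alkoxide | C1O[C@H]1[C@@](C)(O)CC/C=C(\C)CCC=C(C)C | intermediate (not isolated)
4 | [(3R,4S,7E)-4-hydroxy-4,8,12-trimethyl-3-oxidotrideca-7,11-dien-1-yl]dimethylsulfonium | C[S+](C)CC[C@@H]([O-])[C@@](C)(O)CC/C=C(\C)CCC=C(C)C | intermediate (not isolated)
5 | (3R,4S,7E)-4,8,12-trimethyltrideca-1,7,11-triene-3,4-diol | C=C[C@@H](O)[C@@](C)(O)CC/C=C(\C)CCC=C(C)C | intermediate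
6 | (4S,5R)-4-[(3E)-4,8-dimethylnona-3,7-dien-1-yl]-2,2,4-trimethyl-5-vinyl-1,3-dioxolane | C=C[C@H]1OC(C)(C)O[C@@]1(C)CC/C=C(\C)CCC=C(C)C | intermediate
7 | (2E,6E)-2,6-dimethyl-9-[(4S,5R)-2,2,4-trimethyl-5-vinyl-1,3-dioxolan-4-yl]nona-2,6-dien-1-ol | C=C[C@H]1OC(C)(C)O[C@@]1(C)CC/C=C(\C)CC/C=C(\C)CO | intermediate
8 | (2E,6E)-2,6-dimethyl-9-[(4S,5R)-2,2,4-trimethyl-5-vinyl-1,3-dioxolan-4-yl]nona-2,6-dienal | C=C[C@H]1OC(C)(C)O[C@@]1(C)CC/C=C(\C)CC/C=C(\C)C=O | intermediate
9 | allyl 4-methoxybenzyl ether | C=CCOCc1ccc(OC)cc1 | starting material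
10 | [(2Z)-3-(4-methoxybenzyloxy)prop-2-en-1-yl]lithium | [Li]C/C=C\OCc1ccc(OC)cc1 | intermediate (not isolated)
11 | lithium methoxy[(2Z)-3-(4-methoxybenzyloxy)prop-2-en-1-yl]bis[(1S,2R,3S,5S)-isopinocampheyl]borate | [Li+].CO[B-](C/C=C\OCc1ccc(OC)cc1)([C@H]1C[C@H]2C[C@@H]([C@@H]1C)C2(C)C)[C@H]1C[C@H]2C[C@@H]([C@@H]1C)C2(C)C | intermediate (not isolated)
12 | [(2Z)-3-(4-methoxybenzyloxy)prop-2-en-1-yl]bis[(1S,2R,3S,5S)-isopinocampheyl]borane | COc1ccc(CO/C=C\CB([C@H]2C[C@H]3C[C@@H]([C@@H]2C)C3(C)C)[C@H]2C[C@H]3C[C@@H]([C@@H]2C)C3(C)C)cc1 | intermediate (not isolated)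
13 | bis(isopinocampheyl)borinate of 14 at O13 | C=C[C@H]1OC(C)(C)O[C@@]1(C)CC/C=C(\C)CC/C=C(\C)[C@H](OB([C@H]2C[C@H]3C[C@@H]([C@@H]2C)C3(C)C)[C@H]2C[C@H]3C[C@@H]([C@@H]2C)C3(C)C)[C@@H](OCc1ccc(OC)cc1)C=C | intermediate (not isolated)
14 | (3S,4S,5E,9E)-3-(4-methoxybenzyloxy)-5,9-dimethyl-12-[(4S,5R)-2,2,4-trimethyl-5-vinyl-1,3-dioxolan-4-yl]dodeca-1,5,9-trien-4-ol | C=C[C@H]1OC(C)(C)O[C@@]1(C)CC/C=C(\C)CC/C=C(\C)[C@H](O)[C@@H](OCc1ccc(OC)cc1)C=C | intermediate
15 | 4-O-triisopropylsilyl ether of 14 | C=C[C@H]1OC(C)(C)O[C@@]1(C)CC/C=C(\C)CC/C=C(\C)[C@H](O[Si](C(C)C)(C(C)C)C(C)C)[C@@H](OCc1ccc(OC)cc1)C=C | intermediate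
16 | (3S,4S,5E,9E)-5,9-dimethyl-4-(triisopropylsilyloxy)-12-[(4S,5R)-2,2,4-trimethyl-5-vinyl-1,3-dioxolan-4-yl]dodeca-1,5,9-trien-3-ol | C=C[C@H]1OC(C)(C)O[C@@]1(C)CC/C=C(\C)CC/C=C(\C)[C@H](O[Si](C(C)C)(C(C)C)C(C)C)[C@@H](O)C=C | intermediate
17 | (1E,3R,4S,7E,11E,13S,14S)-3,4-(isopropylidenedioxy)-4,8,12-trimethyl-13-(triisopropylsilyloxy)cyclotetradeca-1,7,11-trien-14-ol | O[C@H]1/C=C/[C@H]2OC(C)(C)O[C@@]2(C)CC/C=C(\C)CC/C=C(\C)[C@@H]1O[Si](C(C)C)(C(C)C)C(C)C | intermediate
18 | 2,3-dibromopropene | C=C(Br)CBr | starting material
19 | 14-O-(2-bromoprop-2-en-1-yl) ether of 17 | C=C(Br)CO[C@H]1/C=C/[C@H]2OC(C)(C)O[C@@]2(C)CC/C=C(\C)CC/C=C(\C)[C@@H]1O[Si](C(C)C)(C(C)C)C(C)C | intermediate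
20 | (1E,3R,4S,7E,11E,13S,14S)-14-(2-bromoprop-2-en-1-yloxy)-3,4-(isopropylidenedioxy)-4,8,12-trimethylcyclotetradeca-1,7,11-trien-13-ol | C=C(Br)CO[C@H]1/C=C/[C@H]2OC(C)(C)O[C@@]2(C)CC/C=C(\C)CC/C=C(\C)[C@@H]1O | intermediate
21 | 13-O-acetate of 20 (precursor of the key step) | C=C(Br)CO[C@H]1/C=C/[C@H]2OC(C)(C)O[C@@]2(C)CC/C=C(\C)CC/C=C(\C)[C@@H]1OC(C)=O | intermediate
22 | (1S,3R,4S,7E,11E,13S,14S)-13-acetoxy-3,4-(isopropylidenedioxy) macrocycle trans-fused at C1/C14 to a 3-methyleneoxolane (product of the key step) | C=C1CO[C@H]2[C@H]1C[C@H]1OC(C)(C)O[C@@]1(C)CC/C=C(\C)CC/C=C(\C)[C@@H]2OC(C)=O | intermediate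
23 | (1S,3R,4S,7E,11E,13S,14S)-13-acetoxy-3,4-(isopropylidenedioxy) α-methylene-γ-lactone | C=C1C(=O)O[C@H]2[C@H]1C[C@H]1OC(C)(C)O[C@@]1(C)CC/C=C(\C)CC/C=C(\C)[C@@H]2OC(C)=O | intermediate
24 | (1S,3R,4S,7E,11E,13S,14S)-13-acetoxy-3,4-dihydroxy α-methylene-γ-lactone | C=C1C(=O)O[C@H]2[C@H]1C[C@@H](O)[C@@](C)(O)CC/C=C(\C)CC/C=C(\C)[C@@H]2OC(C)=O | intermediate
25 | 3-O-methanesulfonate of 24 | C=C1C(=O)O[C@H]2[C@H]1C[C@@H](OS(C)(=O)=O)[C@@](C)(O)CC/C=C(\C)CC/C=C(\C)[C@@H]2OC(C)=O | intermediate
26 | target (1S,3S,4S,7E,11E,13S,14S) | C=C1C(=O)O[C@H]2[C@H]1C[C@@H]1O[C@@]1(C)CC/C=C(\C)CC/C=C(\C)[C@@H]2OC(C)=O | target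

## Step count and least certain steps

Total: 17 steps. Longest linear sequence: 17 steps from 1; 9 and 18 enter as one-step building blocks.

Step 13 (key step). Three processes may go wrong. Hydrogen may be transferred to the σ-vinyl radical before it closes, from tin hydride or by a 1,5-shift from C13–H. The C2 radical may add across the ring to C7 before it is reduced. C15 may be delivered to the wrong face of C1 if the macrocycle adopts another local conformation. Fallback (sets out from 17, comes back at 23): the ring oxygen tether carries an alkyl radical instead. 17 is treated with ethyl vinyl ether and N-bromosuccinimide to give the bromoacetal F1. Bu3SnH/Et3B closes the same C1–C15 bond and oxolane ring through the slower, more selective primary radical, giving the cyclic acetal F2. CrO3/H2SO4 in acetone, which protects the ketal by mass action, gives the saturated lactone F3. LiN(iPr)2, then CH2=NMe2+ I−, MeI and NaHCO3 give the α-methylene lactone F4. Bu4NF gives the 13-alcohol F5, and Ac2O gives 23. This detour also removes step 14.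

Step 9. An alkylidene formed on C2 may close a six-membered ring onto C7=C8 and cut the chain. This is the expected course whenever the catalyst loads at the C3-side vinyl, because the dioxolane holds C2 and C5 cis. Oligomerisation and some Z alkene are further risks. (H2IMes)(PCy3)Cl2Ru=CHPh (second-generation Grubbs catalyst) would close hindered alkenes better but also attacks trisubstituted alkenes more readily. Fallback (sets out from 8, comes back at 17): the C3-side vinyl is made unable to take up the metal first. Heck arylation of 8 with iodobenzene (Pd(OAc)2, Bu4NCl, NaHCO3, DMF) gives the styryl enal F6. Steps 6 to 8 then give the styryl homoallylic alcohol F7, its silyl ether F8 and the styryl diene alcohol F9. Ring closure of F9 can start only at the C14 vinyl and ends on the styryl group with loss of styrene, giving 17.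

Step 2. The Payne equilibrium lies on the side of the trisubstituted oxirane and passes through a tertiary alkoxide. The ylide may therefore consume 2 too slowly, or decompose before the terminal oxirane is trapped, leaving starting material. Fallback (sets out from 2, comes back at 6): the Payne rearrangement–thiolate opening route. PhSH/NaOH in t-BuOH/H2O gives the phenylthio diol F10 with the same inversion at C3. 2,2-Dimethoxypropane gives the thioether acetonide F11. NaIO4 gives the sulfoxide F12. Pummerer rearrangement (Ac2O, NaOAc) gives the α-acetoxy sulfide F13. i-Bu2AlH at −78 °C gives the aldehyde F14, which Ph3P=CH2 converts into 6. The C3 centre next to the aldehyde can epimerise and would need cold, salt-free olefination.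

Step 14. The chromium reagent may also oxidise the other allylic CH2 groups (C6, C9, C10) to enones, or stall, because a large excess is needed. Fallback (sets out from 17, comes back at 24): C16 is carried into the cyclisation at the aldehyde level. Methoxyallene and N-bromosuccinimide convert 17 into the 2-bromoallyl mixed acetal F15. Bu4NF/AcOH gives the alcohol F16 and Ac2O the acetate F17. The same tin hydride cyclisation gives the 16-methoxy-15-methyleneoxolane F18. Aqueous acetic acid hydrolyses both acetal and ketal to the lactol diol F19, and MnO2 oxidises only the allylic lactol to give 24.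

## Further compounds

F1 | step 13 | 14-O-(2-bromo-1-ethoxyethyl) mixed acetal of 17 (acetal epimers) | CCOC(CBr)O[C@H]1/C=C/[C@H]2OC(C)(C)O[C@@]2(C)CC/C=C(\C)CC/C=C(\C)[C@@H]1O[Si](C(C)C)(C(C)C)C(C)C
F2 | step 13 | 16-ethoxyoxolane trans-fused at C1/C14 (C15 = CH2), 13-O-triisopropylsilyl, 3,4-acetonide | CCOC1O[C@H]2[C@H](C1)C[C@H]1OC(C)(C)O[C@@]1(C)CC/C=C(\C)CC/C=C(\C)[C@@H]2O[Si](C(C)C)(C(C)C)C(C)C
F3 | step 13 | saturated trans-fused γ-lactone, 13-O-triisopropylsilyl, 3,4-acetonide | O=C1O[C@H]2[C@H](C1)C[C@H]1OC(C)(C)O[C@@]1(C)CC/C=C(\C)CC/C=C(\C)[C@@H]2O[Si](C(C)C)(C(C)C)C(C)C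
F4 | step 13 | α-methylene-γ-lactone, 13-O-triisopropylsilyl, 3,4-acetonide | C=C1C(=O)O[C@H]2[C@H]1C[C@H]1OC(C)(C)O[C@@]1(C)CC/C=C(\C)CC/C=C(\C)[C@@H]2O[Si](C(C)C)(C(C)C)C(C)C
F5 | step 13 | α-methylene-γ-lactone 13-alcohol, 3,4-acetonide | C=C1C(=O)O[C@H]2[C@H]1C[C@H]1OC(C)(C)O[C@@]1(C)CC/C=C(\C)CC/C=C(\C)[C@@H]2O
F6 | step 9 | (2E,6E)-2,6-dimethyl-9-[(4S,5R)-2,2,4-trimethyl-5-[(E)-styryl]-1,3-dioxolan-4-yl]nona-2,6-dienal | c1ccccc1/C=C/[C@H]1OC(C)(C)O[C@@]1(C)CC/C=C(\C)CC/C=C(\C)C=O
F7 | step 9 | styryl analogue of 14 | c1ccccc1/C=C/[C@H]1OC(C)(C)O[C@@]1(C)CC/C=C(\C)CC/C=C(\C)[C@H](O)[C@@H](OCc1ccc(OC)cc1)C=C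
F8 | step 9 | styryl analogue of 15 | c1ccccc1/C=C/[C@H]1OC(C)(C)O[C@@]1(C)CC/C=C(\C)CC/C=C(\C)[C@H](O[Si](C(C)C)(C(C)C)C(C)C)[C@@H](OCc1ccc(OC)cc1)C=C
F9 | step 9 | styryl analogue of 16 | c1ccccc1/C=C/[C@H]1OC(C)(C)O[C@@]1(C)CC/C=C(\C)CC/C=C(\C)[C@H](O[Si](C(C)C)(C(C)C)C(C)C)[C@@H](O)C=C
F10 | step 2 | (2S,3S,6E)-3,7,11-trimethyl-1-(phenylsulfanyl)dodeca-6,10-diene-2,3-diol | c1ccccc1SC[C@@H](O)[C@@](C)(O)CC/C=C(\C)CCC=C(C)C
F11 | step 2 | 2,3-acetonide of F10 | c1ccccc1SC[C@H]1OC(C)(C)O[C@@]1(C)CC/C=C(\C)CCC=C(C)C
F12 | step 2 | sulfoxide of F11 (sulfur epimers) | O=S(C[C@H]1OC(C)(C)O[C@@]1(C)CC/C=C(\C)CCC=C(C)C)c1ccccc1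
F13 | step 2 | α-acetoxy sulfide from Pummerer rearrangement of F12 | CC(=O)OC(Sc1ccccc1)[C@H]1OC(C)(C)O[C@@]1(C)CC/C=C(\C)CCC=C(C)C
F14 | step 2 | (4S,5S)-5-[(3E)-4,8-dimethylnona-3,7-dien-1-yl]-2,2,5-trimethyl-1,3-dioxolane-4-carbaldehyde | O=C[C@H]1OC(C)(C)O[C@@]1(C)CC/C=C(\C)CCC=C(C)C
F15 | step 14 | 14-O-(2-bromo-1-methoxyprop-2-en-1-yl) mixed acetal of 17 (acetal epimers) | C=C(Br)C(OC)O[C@H]1/C=C/[C@H]2OC(C)(C)O[C@@]2(C)CC/C=C(\C)CC/C=C(\C)[C@@H]1O[Si](C(C)C)(C(C)C)C(C)C
F16 | step 14 | 13-alcohol from F15 | C=C(Br)C(OC)O[C@H]1/C=C/[C@H]2OC(C)(C)O[C@@]2(C)CC/C=C(\C)CC/C=C(\C)[C@@H]1O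
F17 | step 14 | 13-acetate of F16 | C=C(Br)C(OC)O[C@H]1/C=C/[C@H]2OC(C)(C)O[C@@]2(C)CC/C=C(\C)CC/C=C(\C)[C@@H]1OC(C)=O
F18 | step 14 | 16-methoxy-15-methyleneoxolane trans-fused at C1/C14, 13-acetate, 3,4-acetonide | C=C1C(OC)O[C@H]2[C@H]1C[C@H]1OC(C)(C)O[C@@]1(C)CC/C=C(\C)CC/C=C(\C)[C@@H]2OC(C)=O
F19 | step 14 | 16-hydroxy-15-methyleneoxolane (lactol) 3,4-diol, 13-acetate | C=C1C(O)O[C@H]2[C@H]1C[C@@H](O)[C@@](C)(O)CC/C=C(\C)CC/C=C(\C)[C@@H]2OC(C)=O
A1 | alternative 1 | 14-membered C4 ketone with C5 phenylsulfonyl group, 3-O-(4-methoxybenzyl), 13-O-tert-butyldimethylsilyl, saturated trans-lactone | C1C(=O)O[C@H]2[C@H]1C[C@@H](OCc1ccc(OC)cc1)C(=O)C(S(=O)(=O)c1ccccc1)C/C=C(\C)CC/C=C(\C)[C@@H]2O[Si](C)(C)C(C)(C)C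
A2 | alternative 2 | 14-membered cycloalkyne (C11≡C12) with oxirane and α-methylene lactone, 13-O-triethylsilyl | C=C1C(=O)O[C@H]2[C@H]1C[C@@H]1O[C@@]1(C)CC/C=C(\C)CCC#C[C@@H]2O[Si](CC)(CC)CC
A3 | alternative 3 | α-methylene lactone 3,4-acetonide 13-acetate (identical with 23) | C=C1C(=O)O[C@H]2[C@H]1C[C@H]1OC(C)(C)O[C@@]1(C)CC/C=C(\C)CC/C=C(\C)[C@@H]2OC(C)=O
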